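## Retrosynthetic overview

1. Target ⇐ ozonolysis of a C15 exo-methylene (masked ketone) and acetylation of the C1 tertiary alcohol on the bicyclic dienone.
2. 12-membered carbocycle ⇐ macrocyclising intramolecular aldol addition C5–C6 (cyclopentenone α'-enolate onto the tetrahydrofuran aldehyde), then E1cB dehydration to the E-enone.
3. Open precursor ⇐ Shapiro alkenyl addition (C1–C15) of the C6–C15 chain to (S)-4-silyloxy-3-methylcyclopentenone; the silyloxy centre relays chirality to C1 and is then oxidised away.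
4. Chain ⇐ Julia–Kocienski olefination/hydrogenation (C12–C13) of a tetrahydrofuran aldehyde (from geranyl acetate; prenylboration sets C10, Sharpless epoxidation with 5-exo opening sets C7) with a Roche-ester sulfone (C14).
5. Ring order: tetrahydrofuran (step 3); cyclopentene ring bought in as the meso diacetate; macrocycle last (step 28).

Assumption (locants used below): C1 = acetoxy carbon, C2=C3(Me), C4 = ring ketone, C5(=C6), C7 = THF C(Me), C8, C9, C10 = THF CH, C11 = CMe2, C12, C13, C14 = CH(Me), C15 = chain ketone; chiral reagents such as (+)-Ipc2BH and D-(−)-DET are bought.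

## Route

Step 1
Reactants: 1 geranyl acetate
Product: 3 (2E)-3-methyl-6-oxohex-2-en-1-yl acetate, via epoxide 2 (not isolated)
Conditions: mCPBA, CH2Cl2, 0 °C; then H5IO6, THF/Et2O, 0 °C
Reagents that add atoms: mCPBA, O=C(OO)c1cccc(Cl)c1
Why: Prilezhaev epoxidation is selective for the electron-rich distal trisubstituted alkene (the 2,3-alkene is deactivated by the allylic acetate), and periodic acid opens and cleaves the epoxide (Malaprade-type glycol cleavage) to the aldehyde and acetone.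

Step 2
Reactants: 3 (2E)-3-methyl-6-oxohex-2-en-1-yl acetate
Product: 6 (2E,6S)-3,7,7-trimethylnona-2,8-diene-1,6-diol, via borinate 4 (not isolated), via hydroxy acetate 5 (not isolated)
Conditions: (+)-Ipc2BH [from (−)-α-pinene], 3-methylbuta-1,2-diene, THF, −25 to 0 °C; 3, Et2O, −78 °C; then 3 M NaOH, 30% H2O2, MeOH, 0 °C to rt
Reagents that add atoms: 3-methylbuta-1,2-diene, CC(C)=C=C
Why: Brown asymmetric reverse prenylation: the (−)-α-pinene-derived prenylborane reacts through its γ-carbon in a chair Zimmerman–Traxler transition state on the Re face of the aldehyde, creating the C11 gem-dimethyl carbon and the 10S carbinol, and the alkaline peroxide work-up cleaves the B–O bond and saponifies the acetate.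

Step 3
Reactants: 6 (2E,6S)-3,7,7-trimethylnona-2,8-diene-1,6-diol
Product: 8 (1R)-1-[(2S,5S)-2-methyl-5-(2-methylbut-3-en-2-yl)oxolan-2-yl]ethane-1,2-diol, via epoxy diol 7 (not isolated)
Conditions: Ti(OiPr)4 (0.3 equiv), D-(−)-DET (0.36 equiv), TBHP, 4 Å MS, CH2Cl2, −20 °C; then CSA (cat.), 0 °C to rt
Reagents that add atoms: tert-butyl hydroperoxide, CC(C)(C)OO
Why: Sharpless asymmetric epoxidation with D-(−)-tartrate gives the (2R,3R)-epoxy alcohol, and acid-promoted 5-exo opening by the C10 hydroxyl at the tertiary epoxide carbon proceeds with inversion, fixing C7 as S in a 2,5-trans tetrahydrofuran.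

Step 4
Reactants: 8 (1R)-1-[(2S,5S)-2-methyl-5-(2-methylbut-3-en-2-yl)oxolan-2-yl]ethane-1,2-diol
Product: 10 [(2S,5S)-2-methyl-5-(2-methylbut-3-en-2-yl)oxolan-2-yl]methanol, via aldehyde 9 (not isolated)
Conditions: NaIO4, THF/H2O (pH 7), 0 °C to rt; then NaBH4, MeOH, 0 °C
Reagents that add atoms: none
Why: Malaprade cleavage of the terminal 1,2-diol removes the extra carbon as formaldehyde, and borohydride reduction of the non-enolisable α-alkoxy aldehyde gives the C6 alcohol with C7 untouched.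

Step 5
Reactants: 10 [(2S,5S)-2-methyl-5-(2-methylbut-3-en-2-yl)oxolan-2-yl]methanol
Product: 11 tert-butyl{[(2S,5S)-2-methyl-5-(2-methylbut-3-en-2-yl)oxolan-2-yl]methoxy}diphenylsilane
Conditions: TBDPSCl, imidazole, DMAP (cat.), DMF, rt
Reagents that add atoms: tert-butyldiphenylsilyl chloride, CC(C)(C)[Si](Cl)(c1ccccc1)c1ccccc1
Why: Silyl ether formation on the only hydroxyl; TBDPS is chosen because it survives ozone, KN(SiMe3)2, hydrogenation, mild aqueous acid and n-BuLi.

Step 6
Reactants: 11 tert-butyl{[(2S,5S)-2-methyl-5-(2-methylbut-3-en-2-yl)oxolan-2-yl]methoxy}diphenylsilane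
Product: 13 2-[(2S,5S)-5-{[(tert-butyldiphenylsilyl)oxy]methyl}-5-methyloxolan-2-yl]-2-methylpropanal, via ozonide 12 (not isolated)
Conditions: O3, CH2Cl2, −78 °C; then Me2S, −78 °C to rt
Reagents that add atoms: ozone, [O-][O+]=O
Why: Ozonolysis (Criegee mechanism, reductive work-up) of the only alkene turns the vinyl group into the non-enolisable C12 aldehyde.

Step 7
Reactants: 14 methyl (2R)-3-hydroxy-2-methylpropanoate
Product: 15 methyl (2R)-3-[(tert-butyldimethylsilyl)oxy]-2-methylpropanoate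
Conditions: TBSCl, imidazole, CH2Cl2, 0 °C to rt
Reagents that add atoms: tert-butyldimethylsilyl chloride, CC(C)(C)[Si](C)(C)Cl
Why: Silyl protection of the primary alcohol so that the ester can be converted without β-elimination; the stereocentre is not touched.

Step 8
Reactants: 15 methyl (2R)-3-[(tert-butyldimethylsilyl)oxy]-2-methylpropanoate
Product: 16 (2R)-3-[(tert-butyldimethylsilyl)oxy]-N-methoxy-N,2-dimethylpropanamide
Conditions: MeNHOMe·HCl, i-PrMgCl, THF, −20 °C
Reagents that add atoms: N,O-dimethylhydroxylamine hydrochloride, CNOC.Cl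
Why: Weinreb amide formation by aminolysis of the ester with the chloromagnesium amide at low temperature, conditions that do not enolise the α-stereocentre.

Step 9
Reactants: 16 (2R)-3-[(tert-butyldimethylsilyl)oxy]-N-methoxy-N,2-dimethylpropanamide
Product: 17 (3R)-4-[(tert-butyldimethylsilyl)oxy]-3-methylbutan-2-one
Conditions: MeMgBr, THF, 0 °C; cold aq. NH4Cl
Reagents that add atoms: methylmagnesium bromide, C[Mg]Br
Why: Weinreb ketone synthesis; the chelated tetrahedral magnesium adduct prevents over-addition and collapses to the methyl ketone only on cold work-up, so C14 is not epimerised.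

Step 10
Reactants: 17 (3R)-4-[(tert-butyldimethylsilyl)oxy]-3-methylbutan-2-one
Product: 18 tert-butyldimethyl[(2R)-2-(2-methyl-1,3-dioxolan-2-yl)propoxy]silane
Conditions: TMSOCH2CH2OTMS, TMSOTf (5 mol%), CH2Cl2, −78 to −20 °C; pyridine quench
Reagents that add atoms: 1,2-bis(trimethylsilyloxy)ethane, C[Si](C)(C)OCCO[Si](C)(C)C
Why: Noyori ketalisation (silyl transfer under aprotic low-temperature conditions) masks the ketone without enolising the adjacent C14 centre or cleaving the TBS ether.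

Step 11
Reactants: 18 tert-butyldimethyl[(2R)-2-(2-methyl-1,3-dioxolan-2-yl)propoxy]silane
Product: 19 (2R)-2-(2-methyl-1,3-dioxolan-2-yl)propan-1-ol
Conditions: Bu4NF, THF, 0 °C to rt
Reagents that add atoms: none
Why: Fluoride-mediated desilylation frees the primary alcohol while the base-stable ketal stays.

Step 12
Reactants: 19 (2R)-2-(2-methyl-1,3-dioxolan-2-yl)propan-1-ol
Product: 20 5-{[(2S)-2-(2-methyl-1,3-dioxolan-2-yl)propyl]sulfanyl}-1-phenyl-1H-tetrazole
Conditions: 1-phenyl-1H-tetrazole-5-thiol, PPh3, DIAD, THF, 0 °C to rt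
Reagents that add atoms: 1-phenyl-1H-tetrazole-5-thiol, SC1=NN=NN1c1ccccc1
Why: Mitsunobu thioetherification (SN2 on the primary alkoxyphosphonium salt) installs the tetrazolyl sulfide without touching C14 (the descriptor changes only because sulfur outranks oxygen).

Step 13
Reactants: 20 5-{[(2S)-2-(2-methyl-1,3-dioxolan-2-yl)propyl]sulfanyl}-1-phenyl-1H-tetrazole
Product: 21 5-{[(2S)-2-(2-methyl-1,3-dioxolan-2-yl)propyl]sulfonyl}-1-phenyl-1H-tetrazole
Conditions: (NH4)6Mo7O24·4H2O (10 mol%), 30% H2O2, EtOH, 0 °C to rt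
Reagents that add atoms: hydrogen peroxide, OO
Why: Molybdate-catalysed peroxide oxidation of the sulfide through the sulfoxide gives the Julia–Kocienski sulfone; the ketal tolerates the near-neutral medium.

Step 14
Reactants: 21 5-{[(2S)-2-(2-methyl-1,3-dioxolan-2-yl)propyl]sulfonyl}-1-phenyl-1H-tetrazole; 13 2-[(2S,5S)-5-{[(tert-butyldiphenylsilyl)oxy]methyl}-5-methyloxolan-2-yl]-2-methylpropanal
Product: 23 tert-butyl({(2S,5S)-2-methyl-5-[(5R)-2-methyl-5-(2-methyl-1,3-dioxolan-2-yl)hex-3-en-2-yl]oxolan-2-yl}methoxy)diphenylsilane (E/Z mixture), via sulfonyl carbanion 22 (not isolated)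
Conditions: KN(SiMe3)2, DME, −60 °C; then 13, −60 °C to rt
Reagents that add atoms: none
Why: Julia–Kocienski olefination: the metalated sulfone adds to the non-enolisable neopentyl aldehyde, and Smiles rearrangement with loss of SO2 and the tetrazolone forms the C12=C13 bond, whose geometry is irrelevant because it is hydrogenated next.

Step 15
Reactants: 23 tert-butyl({(2S,5S)-2-methyl-5-[(5R)-2-methyl-5-(2-methyl-1,3-dioxolan-2-yl)hex-3-en-2-yl]oxolan-2-yl}methoxy)diphenylsilane
Product: 24 tert-butyl({(2S,5S)-2-methyl-5-[(5R)-2-methyl-5-(2-methyl-1,3-dioxolan-2-yl)hexan-2-yl]oxolan-2-yl}methoxy)diphenylsilane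
Conditions: H2 (1 atm), PtO2, EtOAc, rt
Reagents that add atoms: none
Why: Heterogeneous hydrogenation of the only C=C; PtO2 is used in place of palladium to avoid allylic double-bond migration that could erode C14.

Step 16
Reactants: 24 tert-butyl({(2S,5S)-2-methyl-5-[(5R)-2-methyl-5-(2-methyl-1,3-dioxolan-2-yl)hexan-2-yl]oxolan-2-yl}methoxy)diphenylsilane
Product: 25 (3R)-6-[(2S,5S)-5-{[(tert-butyldiphenylsilyl)oxy]methyl}-5-methyloxolan-2-yl]-3,6-dimethylheptan-2-one
Conditions: PPTS, acetone/H2O (10:1), 55 °C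
Reagents that add atoms: water, O
Why: Mild acid-catalysed ketal hydrolysis releases the methyl ketone while the TBDPS ether and the tetrahydrofuran survive and the α-methine is not enolised appreciably.

Step 17
Reactants: 25 (3R)-6-[(2S,5S)-5-{[(tert-butyldiphenylsilyl)oxy]methyl}-5-methyloxolan-2-yl]-3,6-dimethylheptan-2-one
Product: 26 (E)-2,4,6-triisopropylbenzenesulfonylhydrazone of 25
Conditions: 2,4,6-triisopropylbenzenesulfonyl hydrazide, THF, 4 Å MS, rt
Reagents that add atoms: 2,4,6-triisopropylbenzenesulfonyl hydrazide, CC(C)c1cc(C(C)C)c(S(=O)(=O)NN)c(C(C)C)c1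
Why: Hydrazone condensation; the bulky sulfonamide lies anti to the branched C14 side (E-hydrazone), which later directs deprotonation to the methyl group.

Step 18
Reactants: 27 cis-cyclopent-4-ene-1,3-diyl diacetate (meso)
Product: 28 (1R,4S)-4-hydroxycyclopent-2-en-1-yl acetate
Conditions: electric eel acetylcholinesterase, 0.1 M phosphate buffer (pH 6.9), rt
Reagents that add atoms: none
Why: Enzymatic desymmetrisation: the esterase hydrolyses only one of the two enantiotopic acetates of the meso diester, which sets both stereocentres.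

Step 19
Reactants: 28 (1R,4S)-4-hydroxycyclopent-2-en-1-yl acetate
Product: 29 (1R,4S)-4-[(tert-butyldimethylsilyl)oxy]cyclopent-2-en-1-yl acetate
Conditions: TBSCl, imidazole, DMF, rt
Reagents that add atoms: tert-butyldimethylsilyl chloride, CC(C)(C)[Si](C)(C)Cl
Why: Silylation of the free alcohol differentiates the two oxygens.

Step 20
Reactants: 29 (1R,4S)-4-[(tert-butyldimethylsilyl)oxy]cyclopent-2-en-1-yl acetate
Product: 30 (1R,4S)-4-[(tert-butyldimethylsilyl)oxy]cyclopent-2-en-1-ol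
Conditions: K2CO3 (cat.), MeOH, 0 °C to rt
Reagents that add atoms: none
Why: Base-catalysed transesterification (methanolysis) removes the acetate without affecting the TBS ether.

Step 21
Reactants: 30 (1R,4S)-4-[(tert-butyldimethylsilyl)oxy]cyclopent-2-en-1-ol
Product: 31 (4S)-4-[(tert-butyldimethylsilyl)oxy]cyclopent-2-en-1-one
Conditions: MnO2, CH2Cl2, rt
Reagents that add atoms: none
Why: MnO2 oxidation of the allylic alcohol gives the enone; the remaining silyloxy stereocentre is now C4 (S).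

Step 22
Reactants: 31 (4S)-4-[(tert-butyldimethylsilyl)oxy]cyclopent-2-en-1-one
Product: 32 tert-butyldimethyl({(1S,2S)-2-methyl-4-[(trimethylsilyl)oxy]cyclopent-3-en-1-yl}oxy)silane
Conditions: CuI, MeLi (2 equiv), Et2O, 0 °C; then TMSCl, 31, THF, −78 °C; Et3N quench
Reagents that add atoms: lithium dimethylcuprate (from CuI and MeLi), [Li+].C[Cu-]C; chlorotrimethylsilane, C[Si](C)(C)Cl
Why: Gilman cuprate conjugate addition anti to the silyloxy group with in situ TMSCl trapping gives the silyl enol ether, which prevents β-elimination of the silyloxy group from the enolate.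

Step 23
Reactants: 32 tert-butyldimethyl({(1S,2S)-2-methyl-4-[(trimethylsilyl)oxy]cyclopent-3-en-1-yl}oxy)silane
Product: 33 (4S)-4-[(tert-butyldimethylsilyl)oxy]-3-methylcyclopent-2-en-1-one
Conditions: Pd(OAc)2 (1.05 equiv), MeCN, rt
Reagents that add atoms: none
Why: Saegusa–Ito oxidation (palladium enolate, β-hydride elimination from C3) regenerates the enone with the methyl group now on the β-carbon and C4 unchanged.

Step 24
Reactants: 26 (E)-2,4,6-triisopropylbenzenesulfonylhydrazone of 25; 33 (4S)-4-[(tert-butyldimethylsilyl)oxy]-3-methylcyclopent-2-en-1-one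
Product: 37 (1R,4S)-4-[(tert-butyldimethylsilyl)oxy]-1-{(3R)-6-[(2S,5S)-5-{[(tert-butyldiphenylsilyl)oxy]methyl}-5-methyloxolan-2-yl]-3,6-dimethylhept-1-en-2-yl}-3-methylcyclopent-2-en-1-ol, via dianion 34 (not isolated), via alkenyllithium 35 (not isolated), via alkenylcerium dichloride 36 (not isolated)
Conditions: n-BuLi (2.2 equiv), THF, −78 to 0 °C; CeCl3, −78 °C; then 33, −78 °C; aq. NH4Cl
Reagents that add atoms: none
Why: Shapiro reaction (syn deprotonation at the methyl group, loss of sulfinate and N2) gives the 2-lithio-1-alkene, and its weakly basic organocerium derivative adds 1,2 to the enone on the face anti to the C4 silyloxy group, which sets the C1 carbinol (OH cis to OTBS).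

Step 25
Reactants: 37 the bis-silylated cyclopentenol described in step 24
Product: 38 (1R,4S)-1-{(3R)-6-[(2S,5S)-5-(hydroxymethyl)-5-methyloxolan-2-yl]-3,6-dimethylhept-1-en-2-yl}-3-methylcyclopent-2-ene-1,4-diol
Conditions: Bu4NF (excess), THF, rt to 40 °C
Reagents that add atoms: none
Why: Global fluoride desilylation removes both silyl ethers; the tertiary bis-allylic alcohol is stable to the basic medium.

Step 26
Reactants: 38 (1R,4S)-1-{(3R)-6-[(2S,5S)-5-(hydroxymethyl)-5-methyloxolan-2-yl]-3,6-dimethylhept-1-en-2-yl}-3-methylcyclopent-2-ene-1,4-diol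
Product: 39 (2S,5S)-5-{(5R)-6-[(1R)-1-hydroxy-3-methyl-4-oxocyclopent-2-en-1-yl]-2,5-dimethylhept-6-en-2-yl}-2-methyloxolane-2-carbaldehyde
Conditions: Dess–Martin periodinane (2.5 equiv), pyridine, CH2Cl2, 0 °C to rt
Reagents that add atoms: none
Why: Dess–Martin oxidation converts the primary alcohol into the C6 aldehyde and the secondary allylic alcohol into the C4 enone in one operation, while the tertiary alcohol cannot be oxidised.

Step 27
Reactants: 39 (2S,5S)-5-{(5R)-6-[(1R)-1-hydroxy-3-methyl-4-oxocyclopent-2-en-1-yl]-2,5-dimethylhept-6-en-2-yl}-2-methyloxolane-2-carbaldehyde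
Product: 40 triethylsilyl ether of 39 at the C1 tertiary alcohol
Conditions: TESOTf, 2,6-lutidine, CH2Cl2, −78 °C
Reagents that add atoms: triethylsilyl triflate, CC[Si](CC)(CC)OS(=O)(=O)C(F)(F)F
Why: Silylation of the tertiary alcohol blocks retro-aldol cleavage and makes the β-oxygen a poor leaving group for the enolate chemistry that follows.

Step 28
Reactants: 40 triethylsilyl ether of 39 at the C1 tertiary alcohol
Product: 42 macrocyclic aldol (C5–C6 bond closed; C6–OH; C1–OTES; C15 exo-methylene; mixture at C5 and C6), via lithium enolate 41 (not isolated)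
Conditions: LiN(SiMe3)2 (1.3 equiv), THF, −78 °C, syringe-pump addition of 40 (final 2 mM), −78 to −40 °C; AcOH quench at −78 °C
Reagents that add atoms: none
Why: Intramolecular aldol addition as the macrocyclisation: kinetic deprotonation at C5, the only acidic site (C15 is still an alkene and the aldehyde has no α-hydrogen), and attack on the reactive α-alkoxy aldehyde at high dilution close the 12-membered ring, the new C5 and C6 centres being removed in the next step.

Step 29
Reactants: 42 macrocyclic aldol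
Product: 44 C1-O-triethylsilyl (5E)-dienone macrocycle with C15 exo-methylene, via mesylate 43 (not isolated)
Conditions: MsCl, Et3N, CH2Cl2, 0 °C; then DBU, rt
Reagents that add atoms: none
Why: Mesylation of the secondary aldol hydroxyl and E1cB elimination give the conjugated exocyclic enone, the E isomer (C7 anti to the carbonyl, C1 and C7 cis in the ring) being the expected thermodynamic geometry.

Step 30
Reactants: 44 C1-O-triethylsilyl (5E)-dienone macrocycle
Product: 45 C1 tertiary alcohol (5E)-dienone macrocycle with C15 exo-methylene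
Conditions: HF·pyridine, pyridine, THF, 0 °C to rt
Reagents that add atoms: none
Why: Fluoride cleavage of the tertiary silyl ether under buffered conditions that leave the cross-conjugated dienone alone.

Step 31
Reactants: 45 C1 tertiary alcohol (5E)-dienone macrocycle
Product: 46 C1 acetate (5E)-dienone macrocycle with C15 exo-methylene
Conditions: Ac2O, DMAP, Et3N, CH2Cl2, rt to 35 °C
Reagents that add atoms: acetic anhydride, CC(=O)OC(C)=O
Why: DMAP-catalysed acylation of the hindered tertiary alcohol, safe now because C5 no longer carries a hydrogen and the acetate cannot be eliminated.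

Step 32
Reactants: 46 C1 acetate (5E)-dienone macrocycle with C15 exo-methylene
Product: 48 CNP0144863.1 (target), via ozonide 47 (not isolated)
Conditions: O3, CH2Cl2, −78 °C (Sudan Red 7B end point); then Me2S, −78 °C to rt
Reagents that add atoms: ozone, [O-][O+]=O
Why: Chemoselective ozonolysis: electrophilic ozone cleaves the isolated 1,1-disubstituted alkene much faster than the two electron-poor enone double bonds, unveiling the C15 ketone without ever exposing C14 to base.

## Compound list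

1 | geranyl acetate, (2E)-3,7-dimethylocta-2,6-dien-1-yl acetate | CC(C)=CCC/C(C)=C/COC(C)=O | starting material
2 | racemic (2E)-6,7-epoxy-3,7-dimethyloct-2-en-1-yl acetate (not isolated) | CC1(C)OC1CC/C(C)=C/COC(C)=O | intermediate
3 | (2E)-3-methyl-6-oxohex-2-en-1-yl acetate | O=CCC/C(C)=C/COC(C)=O | intermediate
4 | O-bis(isopinocampheyl)borinate of 5 (not isolated) | CC(=O)OC/C=C(C)/CC[C@H](OB([C@H]1C[C@H]2C[C@@H]([C@@H]1C)C2(C)C)[C@H]1C[C@H]2C[C@@H]([C@@H]1C)C2(C)C)C(C)(C)C=C | intermediate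
5 | (2E,6S)-6-hydroxy-3,7,7-trimethylnona-2,8-dien-1-yl acetate (not isolated) | CC(=O)OC/C=C(C)/CC[C@H](O)C(C)(C)C=C | intermediate
6 | (2E,6S)-3,7,7-trimethylnona-2,8-diene-1,6-diol | OC/C=C(C)/CC[C@H](O)C(C)(C)C=C | intermediate
7 | {(2R,3R)-3-[(3S)-3-hydroxy-4,4-dimethylhex-5-en-1-yl]-3-methyloxiran-2-yl}methanol (not isolated) | OC[C@H]1O[C@]1(C)CC[C@H](O)C(C)(C)C=C | intermediate
8 | (1R)-1-[(2S,5S)-2-methyl-5-(2-methylbut-3-en-2-yl)oxolan-2-yl]ethane-1,2-diol | OC[C@@H](O)[C@]1(C)CC[C@H](O1)C(C)(C)C=C | intermediate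
9 | (2S,5S)-2-methyl-5-(2-methylbut-3-en-2-yl)oxolane-2-carbaldehyde (not isolated) | O=C[C@]1(C)CC[C@H](O1)C(C)(C)C=C | intermediate
10 | [(2S,5S)-2-methyl-5-(2-methylbut-3-en-2-yl)oxolan-2-yl]methanol | OC[C@]1(C)CC[C@H](O1)C(C)(C)C=C | intermediate
11 | tert-butyl{[(2S,5S)-2-methyl-5-(2-methylbut-3-en-2-yl)oxolan-2-yl]methoxy}diphenylsilane | CC(C)(C)[Si](OC[C@]1(C)CC[C@H](O1)C(C)(C)C=C)(c1ccccc1)c1ccccc1 | intermediate
12 | 1,2,4-trioxolane (ozonide) of the vinyl group of 11 (not isolated) | CC(C)(C)[Si](OC[C@]1(C)CC[C@H](O1)C(C)(C)C1OCOO1)(c1ccccc1)c1ccccc1 | intermediate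
13 | 2-[(2S,5S)-5-{[(tert-butyldiphenylsilyl)oxy]methyl}-5-methyloxolan-2-yl]-2-methylpropanal | CC(C)(C)[Si](OC[C@]1(C)CC[C@H](O1)C(C)(C)C=O)(c1ccccc1)c1ccccc1 | intermediate
14 | methyl (2R)-3-hydroxy-2-methylpropanoate (Roche ester) | COC(=O)[C@H](C)CO | starting material
15 | methyl (2R)-3-[(tert-butyldimethylsilyl)oxy]-2-methylpropanoate | COC(=O)[C@H](C)CO[Si](C)(C)C(C)(C)C | intermediate
16 | (2R)-3-[(tert-butyldimethylsilyl)oxy]-N-methoxy-N,2-dimethylpropanamide | CON(C)C(=O)[C@H](C)CO[Si](C)(C)C(C)(C)C | intermediate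
17 | (3R)-4-[(tert-butyldimethylsilyl)oxy]-3-methylbutan-2-one | CC(=O)[C@H](C)CO[Si](C)(C)C(C)(C)C | intermediate
18 | tert-butyldimethyl[(2R)-2-(2-methyl-1,3-dioxolan-2-yl)propoxy]silane | CC1(OCCO1)[C@H](C)CO[Si](C)(C)C(C)(C)C | intermediate
19 | (2R)-2-(2-methyl-1,3-dioxolan-2-yl)propan-1-ol | CC1(OCCO1)[C@H](C)CO | intermediate
20 | 5-{[(2S)-2-(2-methyl-1,3-dioxolan-2-yl)propyl]sulfanyl}-1-phenyl-1H-tetrazole | CC1(OCCO1)[C@H](C)CSC1=NN=NN1c1ccccc1 | intermediate
21 | 5-{[(2S)-2-(2-methyl-1,3-dioxolan-2-yl)propyl]sulfonyl}-1-phenyl-1H-tetrazole | CC1(OCCO1)[C@H](C)CS(=O)(=O)C1=NN=NN1c1ccccc1 | intermediate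
22 | potassium α-sulfonyl carbanion of 21 (not isolated) | CC1(OCCO1)[C@H](C)[CH-]S(=O)(=O)C1=NN=NN1c1ccccc1.[K+] | intermediate
23 | tert-butyl({(2S,5S)-2-methyl-5-[(5R)-2-methyl-5-(2-methyl-1,3-dioxolan-2-yl)hex-3-en-2-yl]oxolan-2-yl}methoxy)diphenylsilane (E/Z mixture) | CC(C)(C)[Si](OC[C@]1(C)CC[C@H](O1)C(C)(C)C=C[C@@H](C)C1(C)OCCO1)(c1ccccc1)c1ccccc1 | intermediate
24 | tert-butyl({(2S,5S)-2-methyl-5-[(5R)-2-methyl-5-(2-methyl-1,3-dioxolan-2-yl)hexan-2-yl]oxolan-2-yl}methoxy)diphenylsilane | CC(C)(C)[Si](OC[C@]1(C)CC[C@H](O1)C(C)(C)CC[C@@H](C)C1(C)OCCO1)(c1ccccc1)c1ccccc1 | intermediate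
25 | (3R)-6-[(2S,5S)-5-{[(tert-butyldiphenylsilyl)oxy]methyl}-5-methyloxolan-2-yl]-3,6-dimethylheptan-2-one | CC(C)(C)[Si](OC[C@]1(C)CC[C@H](O1)C(C)(C)CC[C@@H](C)C(C)=O)(c1ccccc1)c1ccccc1 | intermediate
26 | (E)-2,4,6-triisopropylbenzenesulfonylhydrazone of 25 | CC(C)(C)[Si](OC[C@]1(C)CC[C@H](O1)C(C)(C)CC[C@@H](C)/C(C)=N/NS(=O)(=O)c1c(C(C)C)cc(C(C)C)cc1C(C)C)(c1ccccc1)c1ccccc1 | intermediate
27 | cis-cyclopent-4-ene-1,3-diyl diacetate (meso) | CC(=O)O[C@@H]1C=C[C@H](OC(C)=O)C1 | starting material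
28 | (1R,4S)-4-hydroxycyclopent-2-en-1-yl acetate | O[C@@H]1C=C[C@H](OC(C)=O)C1 | intermediate
29 | (1R,4S)-4-[(tert-butyldimethylsilyl)oxy]cyclopent-2-en-1-yl acetate | CC(C)(C)[Si](C)(C)O[C@@H]1C=C[C@H](OC(C)=O)C1 | intermediate
30 | (1R,4S)-4-[(tert-butyldimethylsilyl)oxy]cyclopent-2-en-1-ol | CC(C)(C)[Si](C)(C)O[C@@H]1C=C[C@H](O)C1 | intermediate
31 | (4S)-4-[(tert-butyldimethylsilyl)oxy]cyclopent-2-en-1-one | O=C1C=C[C@@H](O[Si](C)(C)C(C)(C)C)C1 | intermediate
32 | tert-butyldimethyl({(1S,2S)-2-methyl-4-[(trimethylsilyl)oxy]cyclopent-3-en-1-yl}oxy)silane | C[Si](C)(C)OC1=C[C@H](C)[C@@H](O[Si](C)(C)C(C)(C)C)C1 | intermediate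
33 | (4S)-4-[(tert-butyldimethylsilyl)oxy]-3-methylcyclopent-2-en-1-one | O=C1C=C(C)[C@@H](O[Si](C)(C)C(C)(C)C)C1 | intermediate
34 | N,C-dilithiated hydrazone from 26 (not isolated) | CC(C)(C)[Si](OC[C@]1(C)CC[C@H](O1)C(C)(C)CC[C@@H](C)C(C[Li])=NN([Li])S(=O)(=O)c1c(C(C)C)cc(C(C)C)cc1C(C)C)(c1ccccc1)c1ccccc1 | intermediate
35 | 2-lithio-1-alkene (C15–Li) from 34 (not isolated) | CC(C)(C)[Si](OC[C@]1(C)CC[C@H](O1)C(C)(C)CC[C@@H](C)C([Li])=C)(c1ccccc1)c1ccccc1 | intermediate
36 | alkenylcerium dichloride from 35 (not isolated) | CC(C)(C)[Si](OC[C@]1(C)CC[C@H](O1)C(C)(C)CC[C@@H](C)C(=C)[Ce](Cl)Cl)(c1ccccc1)c1ccccc1 | intermediate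
37 | (1R,4S)-4-[(tert-butyldimethylsilyl)oxy]-1-{(3R)-6-[(2S,5S)-5-{[(tert-butyldiphenylsilyl)oxy]methyl}-5-methyloxolan-2-yl]-3,6-dimethylhept-1-en-2-yl}-3-methylcyclopent-2-en-1-ol | CC(C)(C)[Si](OC[C@]1(C)CC[C@H](O1)C(C)(C)CC[C@@H](C)C(=C)[C@]1(O)C=C(C)[C@@H](O[Si](C)(C)C(C)(C)C)C1)(c1ccccc1)c1ccccc1 | intermediate
38 | (1R,4S)-1-{(3R)-6-[(2S,5S)-5-(hydroxymethyl)-5-methyloxolan-2-yl]-3,6-dimethylhept-1-en-2-yl}-3-methylcyclopent-2-ene-1,4-diol | OC[C@]1(C)CC[C@H](O1)C(C)(C)CC[C@@H](C)C(=C)[C@]1(O)C=C(C)[C@@H](O)C1 | intermediate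
39 | (2S,5S)-5-{(5R)-6-[(1R)-1-hydroxy-3-methyl-4-oxocyclopent-2-en-1-yl]-2,5-dimethylhept-6-en-2-yl}-2-methyloxolane-2-carbaldehyde | O=C[C@]1(C)CC[C@H](O1)C(C)(C)CC[C@@H](C)C(=C)[C@]1(O)C=C(C)C(=O)C1 | intermediate
40 | triethylsilyl ether of 39 at the C1 tertiary alcohol | O=C[C@]1(C)CC[C@H](O1)C(C)(C)CC[C@@H](C)C(=C)[C@]1(O[Si](CC)(CC)CC)C=C(C)C(=O)C1 | intermediate
41 | lithium C4–C5 enolate of 40 (not isolated) | O=C[C@]1(C)CC[C@H](O1)C(C)(C)CC[C@@H](C)C(=C)[C@]1(O[Si](CC)(CC)CC)C=C(C)C(O[Li])=C1 | intermediate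
42 | macrocyclic aldol: 12-membered ring closed at C5–C6, C6–OH, C1–OTES, C15 exo-methylene (mixture at C5 and C6) | CC[Si](CC)(CC)O[C@@]12C=C(C)C(=O)C1C(O)[C@]1(C)CC[C@H](O1)C(C)(C)CC[C@@H](C)C2=C | intermediate
43 | C6 mesylate of 42 (not isolated) | CC[Si](CC)(CC)O[C@@]12C=C(C)C(=O)C1C(OS(C)(=O)=O)[C@]1(C)CC[C@H](O1)C(C)(C)CC[C@@H](C)C2=C | intermediate
44 | C1-O-triethylsilyl (5E)-dienone macrocycle with C15 exo-methylene | CC[Si](CC)(CC)O[C@@]12C=C(C)C(=O)/C1=C/[C@]1(C)CC[C@H](O1)C(C)(C)CC[C@@H](C)C2=C | intermediate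
45 | C1 tertiary alcohol (5E)-dienone macrocycle with C15 exo-methylene | O[C@@]12C=C(C)C(=O)/C1=C/[C@]1(C)CC[C@H](O1)C(C)(C)CC[C@@H](C)C2=C | intermediate
46 | C1 acetate (5E)-dienone macrocycle with C15 exo-methylene | CC(=O)O[C@@]12C=C(C)C(=O)/C1=C/[C@]1(C)CC[C@H](O1)C(C)(C)CC[C@@H](C)C2=C | intermediate
47 | spiro-1,2,4-trioxolane (ozonide) at C15 of 46 (not isolated) | CC(=O)O[C@@]12C=C(C)C(=O)/C1=C/[C@]1(C)CC[C@H](O1)C(C)(C)CC[C@@H](C)C21OCOO1 | intermediate
48 | CNP0144863.1 | CC(=O)O[C@@]12C=C(C)C(=O)/C1=C/[C@]1(C)CC[C@H](O1)C(C)(C)CC[C@@H](C)C2=O | target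

## Step count and risks

Total step count: 32.
Longest linear sequence: 20 steps (Roche ester 14 to target 48: steps 7–17, then 24–32). The other branches are steps 1–6 (from 1) and steps 18–23 (from 27).

Most likely to fail:

Step 24 (Shapiro generation of a hindered α-branched alkenyl anion and its addition to an enolisable, elimination-prone enone). Fallback: starting from ketone 25, LiN(iPr)2, THF, −78 °C then PhNTf2 gives the kinetic less-substituted enol triflate F1. Me3SnSnMe3, Pd(PPh3)4 (a zerovalent palladium complex), LiCl, THF, 60 °C converts it into the alkenyl(trimethyl)stannane F2. Tin–lithium exchange with MeLi at −78 °C then gives alkenyllithium 35, where the route is rejoined (35 → 36 → 37).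

Step 28 (macrocyclising aldol; competing oligomerisation, retro-aldol or loss of the β-silyloxy group). Fallback: starting from hydroxy keto aldehyde 39, HC(OMe)3, PPTS, MeOH gives the dimethyl acetal F3. TMSOTf, Et3N, CH2Cl2, 0 °C silylates both the tertiary alcohol and the ketone to the bis-silyl 2-silyloxycyclopentadiene F4. Catalytic TMSOTf, CH2Cl2, −78 °C at 1 mM closes the ring by an intramolecular Mukaiyama aldol addition to the oxocarbenium ion, giving the β-methoxy ketone macrocycle F5. DBU eliminates methanol to the trimethylsilyl-protected dienone F6, and HF·pyridine gives alcohol 45, where the route is rejoined.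

Step 32 (ozone must distinguish the hindered exo-methylene from two enone double bonds). Fallback: starting from acetate 46, OsO4 (2 mol%), NMO, acetone/H2O dihydroxylates the isolated electron-rich alkene to the C15 diol F7, and NaIO4, THF/H2O cleaves it to target 48.

Further compounds
F1 | step 24 | 2-triflyloxy-1-alkene (enol triflate of ketone 25 at C15) | CC(C)(C)[Si](OC[C@]1(C)CC[C@H](O1)C(C)(C)CC[C@@H](C)C(=C)OS(=O)(=O)C(F)(F)F)(c1ccccc1)c1ccccc1
F2 | step 24 | 2-(trimethylstannyl)-1-alkene at C15 | CC(C)(C)[Si](OC[C@]1(C)CC[C@H](O1)C(C)(C)CC[C@@H](C)C(=C)[Sn](C)(C)C)(c1ccccc1)c1ccccc1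
F3 | step 28 | C6 dimethyl acetal of 39 | COC(OC)[C@]1(C)CC[C@H](O1)C(C)(C)CC[C@@H](C)C(=C)[C@]1(O)C=C(C)C(=O)C1
F4 | step 28 | C1-O-trimethylsilyl 2-(trimethylsilyloxy)cyclopentadiene of F3 | COC(OC)[C@]1(C)CC[C@H](O1)C(C)(C)CC[C@@H](C)C(=C)[C@]1(O[Si](C)(C)C)C=C(C)C(O[Si](C)(C)C)=C1
F5 | step 28 | macrocyclic β-methoxy ketone (C5–C6 closed, C6–OMe, C1–OTMS) | C[Si](C)(C)O[C@@]12C=C(C)C(=O)C1C(OC)[C@]1(C)CC[C@H](O1)C(C)(C)CC[C@@H](C)C2=C
F6 | step 28 | C1-O-trimethylsilyl (5E)-dienone macrocycle with C15 exo-methylene | C[Si](C)(C)O[C@@]12C=C(C)C(=O)/C1=C/[C@]1(C)CC[C@H](O1)C(C)(C)CC[C@@H](C)C2=C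
F7 | step 32 | C15 tertiary alcohol with hydroxymethyl (1,2-diol from 46) | CC(=O)O[C@@]12C=C(C)C(=O)/C1=C/[C@]1(C)CC[C@H](O1)C(C)(C)CC[C@@H](C)C2(O)CO
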